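Both earlier runs charge the same amount of X and differ in [E], 0.72 M in the north-west run and 1.6 M in the south run, and the flask stands between them at 1.07 M.

common to all: X 0.97 M

| flask | E | remark | time |
|---|---|---|---|
| north-west | 0.72 M | run made earlier |  |
| south | 1.6 M | run made earlier |  |
| flask | 1.07 M |  | 8.0 h |

- north-west (time / h: G / %, X / %): 0.833: 0.4, 98.6; 2.00: 0.9, 96.6; 4.00: 1.3, 92.4; 10.0: 9.0, 82.1
- south (time / h: G / %, X / %): 2.50: 1.4, 93.7; 5.00: 5.8, 90.3; 8.00: 11.4, 83.5; 10.0: 13.8, 80.3

(each reading ± 1 percentage point)

* amount of G in percent of the X charged, at 50 min, 3.0 h and 8.0 h

- given per volume of solution although it is solid: X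
- at the start none of X is in solution
- a reading or a percentage of G counts all its forms, free or not

Two chemists read these tables. The first holds a one-step view, X with E straight to G, so that at a fixed time G goes in direct proportion to [E]. Scaling the south run's 11.4% at 8.00 h down by [E], the first chemist gets 7.62% for the flask at 8.0 h.

The second chemist points to the amounts of X. At 10.0 h the two runs differ by 1.8 percentage points in X, against a scatter of 1 point, although [E] differs 2.22 times. So the second chemist lets X go at its own pace and G come later, from “a dissolved or intermediate pool that is converted to G by an E-dependent step”. That side's forecast is 0.2%, 1.6% and 8.3%.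

On the blackboard, logarithms turn the dispute into one number. At 10.0 h the south run holds 1.53 times the G of the north-west run, and dividing log10 of that by log10 of the [E] ratio gives 0.535. This is the E-exponent, the rise of log G per rise of log [E] at a fixed time, also called the apparent order in E. The first chemist needs it to be one, but this reading, with its scatter, lies lower. Carried from the south run to the flask, it gives my own 9.19% at 8.0 h, which is higher than the forecast's last number and comes from a different reckoning.

The flask gives 0.211%, 2.07% and 8.82%, and at 8.0 h that lies closer to the forecast, 0.52 points away, than to the first chemist's number, 1.2 points away.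

    E + G ⇌ D, settled at all times (K = 0.340 M⁻¹)
    X ⇌ Q, rate k2*(cs2 - [Q]) while solid is left; crystals form when [Q] > cs2 (solubility = 0.190 M, k = 0.130 h⁻¹)
    Q → J (k = 0.0300 h⁻¹)
    Q + E → G (k = 0.250 M⁻¹ h⁻¹)

In this flask X went into solution up to 8.0 h, with 12% of that net turnover done by 0.800 h, and Q, the X in solution, rose from 1.73% then to 6.00% at 8.00 h. While Q stood there, Q + E → G ran, with a half-life of Q by that step of 2.7 h at 3.67 h and 2.9 h at 8.00 h. The first chemist's exponent of one has its ground at early times such as 0.800 h, short of the 2.6 h half-life of Q by that step. Against the south reading at 8.00 h, this flask's G gives an exponent of 0.638, beside 0.535. Carrying 0.535 from this flask to one with twice the E gives 12.8%, and the flask with twice the E stands at 12.6%.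

The readings come from a simulation from invented constants, and the scatter is random.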